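**Assumption:** arteminorin C has no stereocentres and the 3,3'-axis (flanked only by H-4/H-4' and the C2 carbonyls) rotates freely, so the molecule is achiral; "single enantiomer" is taken to mean the single constitutional isomer in the SMILES. The target is 7-hydroxy-6,8-dimethoxycoumarin (isofraxidin unit) joined C3–C3' to 6,7-dihydroxycoumarin (esculetin unit).

## Retrosynthetic overview

1. Final step: global removal of three MOM ethers (acid), which leaves the two methyl ethers and both lactones intact.
2. Key disconnection: the C3–C3' bond, made by a proposed Pd/Ag decarboxylative cross-coupling of an isofraxidin-type coumarin-3-carboxylic acid with a 3-bromo-esculetin bis-MOM ether.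
3. Acid partner: pyranone ring A formed by Knoevenagel–lactonisation of a 2-hydroxybenzaldehyde with Meldrum's acid. The aldehyde comes from 2,6-dimethoxyphenol by MOM protection, ortho-lithiation/borylation/oxidation, and Mg-mediated ortho-formylation.
4. Bromide partner: pyranone ring B is bought intact as esculetin, then MOM-protected and brominated at C3.
5. Ring order: ring B pre-formed, ring A formed in step 4, the two rings joined in step 7.

## Route

**Step 1**
Reactants: 1, 2,6-dimethoxyphenol (syringol)
Product: 2, 1,3-dimethoxy-2-(methoxymethoxy)benzene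
Conditions: NaH, MOMCl, THF/DMF, 0 °C → rt
Reagents that add atoms: chloromethyl methyl ether (MOMCl), COCCl
Why: Williamson-type O-alkylation (MOM protection) of the phenoxide; MOMCl is small and reactive enough for the doubly ortho-substituted phenol.

**Step 2**
Reactants: 2, 1,3-dimethoxy-2-(methoxymethoxy)benzene
Product: 3, 2,4-dimethoxy-3-(methoxymethoxy)phenol
Conditions: n-BuLi, TMEDA, THF, 0 °C → rt; B(OMe)3, −78 °C → rt; then 30% H2O2, AcOH, 0 °C → rt
Reagents that add atoms: hydrogen peroxide, OO (supplies the new phenolic O; B(OMe)3 is transient)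
Why: Directed ortho-metalation next to OMe (C4 and C6 are equivalent by symmetry, as in 1,2,3-trimethoxybenzene), then borylation and oxidative C–B → C–O migration.

**Step 3**
Reactants: 3, 2,4-dimethoxy-3-(methoxymethoxy)phenol
Product: 4, 2-hydroxy-3,5-dimethoxy-4-(methoxymethoxy)benzaldehyde
Conditions: MgCl2, Et3N, (CH2O)n, MeCN, reflux
Reagents that add atoms: paraformaldehyde (formaldehyde), C=O
Why: Casnati–Skattebøl magnesium-phenoxide ortho-formylation; it is ortho-specific, only one ortho C–H is free, and the basic medium preserves the MOM ether.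

**Step 4**
Reactants: 4, 2-hydroxy-3,5-dimethoxy-4-(methoxymethoxy)benzaldehyde; 5, Meldrum's acid
Product: 6, 6,8-dimethoxy-7-(methoxymethoxy)-2-oxo-2H-chromene-3-carboxylic acid
Conditions: piperidine (cat.), AcOH (cat.), EtOH, rt; cold dilute citric acid work-up (pH ≈ 3)
Reagents that add atoms: Meldrum's acid (5, already listed as reactant), CC1(C)OC(=O)CC(=O)O1 (supplies C2, C3 and CO2H; acetone and water are lost)
Why: Knoevenagel condensation followed by phenol attack on the acylal carbonyl (lactonisation with loss of acetone) gives the coumarin-3-carboxylic acid; room temperature and mild work-up keep the MOM group.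

**Step 5**
Reactants: 7, esculetin (6,7-dihydroxy-2H-chromen-2-one)
Product: 8, 6,7-bis(methoxymethoxy)-2H-chromen-2-one
Conditions: MOMCl (3 equiv), i-Pr2NEt, DMF, 0 °C → rt
Reagents that add atoms: chloromethyl methyl ether, COCCl (×2)
Why: Standard bis-MOM protection of the catechol; the lactone is inert to amine base.

**Step 6**
Reactants: 8, 6,7-bis(methoxymethoxy)-2H-chromen-2-one
Product: 9, 3-bromo-6,7-bis(methoxymethoxy)-2H-chromen-2-one
Conditions: Br2 (1.05 equiv), NaHCO3 (s), CH2Cl2, 0 °C; then Et3N, rt
Reagents that add atoms: bromine, BrBr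
Why: Bromine addition across the C3=C4 enoate, then E1cB dehydrobromination (acidic C3–H, benzylic C4–Br leaves) gives the 3-bromocoumarin; the solid buffer scavenges HBr so the MOM ethers survive.

**Step 7 (key step)**
Reactants: 6, 6,8-dimethoxy-7-(methoxymethoxy)-2-oxo-2H-chromene-3-carboxylic acid (1.3 equiv); 9, 3-bromo-6,7-bis(methoxymethoxy)-2H-chromen-2-one
Product: 10, 6,8-dimethoxy-6',7,7'-tris(methoxymethoxy)-2H,2'H-[3,3'-bichromene]-2,2'-dione
Conditions: Pd(OAc)2 (5 mol %), XPhos (10 mol %), Ag2CO3 (1.5 equiv), 4 Å MS, DMSO/1,4-dioxane (1:5), 110 °C, Ar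
Reagents that add atoms: none (CO2 and AgBr are lost)
Why: Proposed new method: a decarboxylative C3–C3' hetero-coupling of two α-pyranone units, in which the Ag(I) carboxylate of 6 extrudes CO2 (helped by the adjacent lactone C=O, as with ortho-substituted benzoates) to give a 3-argentocoumarin, Pd(0) adds oxidatively into the activated α-bromo-enoate C–Br of 9, Ag→Pd transmetalation is driven by AgBr precipitation, and reductive elimination forms the bond with regiochemistry fixed by the CO2H and Br positions; the closest known reaction type is Pd/Ag (or Pd/Cu) decarboxylative biaryl cross-coupling of heteroaromatic carboxylic acids (including coumarin-3-carboxylic acids) with simple aryl halides, not yet shown with a 3-halocoumarin electrophile to give a 3,3'-bicoumarin.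

**Step 8**
Reactants: 10, 6,8-dimethoxy-6',7,7'-tris(methoxymethoxy)-2H,2'H-[3,3'-bichromene]-2,2'-dione
Product: 11, arteminorin C
Conditions: 3 M aq. HCl, MeOH/THF (1:1), 50 °C
Reagents that add atoms: none
Why: Acid-catalysed acetal solvolysis removes all three MOM groups; aryl methyl ethers are untouched and the coumarin lactones are stable (or re-close) under acid.

## Compound list

1 | 2,6-dimethoxyphenol (syringol) | COc1cccc(OC)c1O | starting material
2 | 1,3-dimethoxy-2-(methoxymethoxy)benzene | COCOc1c(OC)cccc1OC | intermediate
3 | 2,4-dimethoxy-3-(methoxymethoxy)phenol | COCOc1c(OC)ccc(O)c1OC | intermediate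
4 | 2-hydroxy-3,5-dimethoxy-4-(methoxymethoxy)benzaldehyde | COCOc1c(OC)cc(C=O)c(O)c1OC | intermediate
5 | Meldrum's acid (2,2-dimethyl-1,3-dioxane-4,6-dione) | CC1(C)OC(=O)CC(=O)O1 | starting material
6 | 6,8-dimethoxy-7-(methoxymethoxy)-2-oxo-2H-chromene-3-carboxylic acid | COCOc1c(OC)cc2cc(C(=O)O)c(=O)oc2c1OC | intermediate
7 | esculetin (6,7-dihydroxy-2H-chromen-2-one) | Oc1cc2ccc(=O)oc2cc1O | starting material
8 | 6,7-bis(methoxymethoxy)-2H-chromen-2-one | COCOc1cc2ccc(=O)oc2cc1OCOC | intermediate
9 | 3-bromo-6,7-bis(methoxymethoxy)-2H-chromen-2-one | COCOc1cc2cc(Br)c(=O)oc2cc1OCOC | intermediate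
10 | 6,8-dimethoxy-6',7,7'-tris(methoxymethoxy)-2H,2'H-[3,3'-bichromene]-2,2'-dione | COCOc1c(OC)cc2cc(-c3cc4cc(OCOC)c(OCOC)cc4oc3=O)c(=O)oc2c1OC | intermediate
11 | arteminorin C (7-hydroxy-6,8-dimethoxy-6',7'-dihydroxy-3,3'-bicoumarin; achiral) | COc1cc2cc(-c3cc4cc(O)c(O)cc4oc3=O)c(=O)oc2c(OC)c1O | target

## Summary

**Total steps:** 8 (convergent: 4 for the acid arm, 2 for the bromide arm, coupling, deprotection).
**Longest linear sequence:** 6 steps (1 → 2 → 3 → 4 → 6 → 10 → 11; steps 1, 2, 3, 4, 7, 8).

**Three steps most likely to fail, with fallbacks**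

1. **Step 7 (proposed new decarboxylative hetero-coupling).** Risks are protodecarboxylation of 6, reductive homocoupling of 9, and Heck-type side reactions. Fallback (known chemistry): Suzuki–Miyaura coupling. Protodecarboxylate 6 (cat. Ag2CO3/AcOH, DMSO) to 7-O-MOM-isofraxidin and brominate it at C3 as in step 6. Convert 9 to its 3-Bpin derivative (B2pin2, Pd(dppf)Cl2, KOAc), then couple the two (Pd(dppf)Cl2, K3PO4, dioxane/H2O) to give 10.
2. **Step 6 (C3-bromination of the electron-rich MOM-protected coumarin).** Risks are competing ring bromination at C5/C8 and HBr-induced MOM loss. Fallback: change the protecting-group order. Acetylate esculetin (Ac2O/pyridine), brominate the deactivated diacetate (Br2 then Et3N, C3-selective addition–elimination), remove the acetates (K2CO3/MeOH), then install the MOM groups to reach 9.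
3. **Step 2 (ortho-lithiation/borylation/oxidation).** Risks are incomplete or unselective lithiation and over-oxidation of the electron-rich phenol. Fallback: reach aldehyde 4 from syringaldehyde by a C–Br route. MOM-protect the 4-OH, brominate at C2 with NBS (as for 3,4,5-trimethoxybenzaldehyde), then carry out Miyaura borylation and NaBO3 oxidation (or Pd-catalysed hydroxylation) of the aryl bromide to give 4 directly, bypassing steps 1–3.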